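All runs are calculated with constants of no real substance.

The easy thing to watch is the target's rate, which shows from the first reading of Tuesday's run.

the same everywhere: gas 65 mM (held)
- Tuesday's: starting material 2.2 M; run made earlier
- flask: starting material 1.5 M; time 10 h

Tuesday's run (percent of the starting material charged)

| time / min | side product / % | target / % |
|---|---|---|
| 4.00 | 0.8 | 4.3 |
| 12.0 | 4.2 | 10.9 |
| 20.0 | 9.2 | 17.7 |
| 30.0 | 15.2 | 23.2 |
| 50.0 | 24.2 | 32.6 |
| 60.0 | 27.0 | 34.5 |

(scatter of a reading: 0.3 percentage points)

- share of side product in side product plus target at 80 s
- share of side product in side product plus target at 25 min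
- share of side product in side product plus target at 10 h

- at the start none of the gas is in solution

In Tuesday's run the target forms at 0.00885 min⁻¹ of the charge over the first 20.0 min. Between 30.0 min and 60.0 min it forms at 0.00377 min⁻¹, which is slower by a factor 2.35 across the 35.0 min between the midpoints of those windows. This reckoning, which is not the forecast's, supposes that the target's rate follows the starting material left, a pseudo-first-order loss:

τ = 35.0 min / ln(2.35) = 41.0 min

Here τ is the lifetime of the starting material, the time in which the starting material left, and with it the target's rate, falls by a factor e; it is a reading from Tuesday's run and carries that run's scatter. Tuesday's run has one charge, so whether τ holds at 1.5 M is untested, and it is taken over as it stands. The slowing then accumulates in the flask as follows: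

left at 60.0 min = exp(−60.0 min / τ) = 23.1%

lifetimes in 10 h: N = 14.6, left = exp(−N) = <0.001%

With <0.001% reckoned left, the share at 10 h is reckoned to be that of a finished flask.

The forecast, which calls the run “essentially complete”, gives 5.5%, 37.5% and 47.5%.

The flask gives 4.10%, 39.0% and 47.8%, each within the forecast's margin.

    gas ⇌ partner, rate k1*(csat - [partner]) (kL = 0.0228 s⁻¹)
    starting material + partner → intermediate A (k = 0.00423 L mol⁻¹ s⁻¹)
    intermediate A → side product (k = 0.00203 s⁻¹)
    intermediate A → decomposed reagent (k = 8.91 × 10⁻⁴ s⁻¹)
    starting material → target (k = 1.81 × 10⁻⁴ s⁻¹)
    intermediate A ⇌ intermediate B (K = 0.323, k = 3.49 × 10⁻⁴ s⁻¹)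

The comparison that counts is the time allowed against the lifetime read from Tuesday's run, 10 h against 41.0 min, or 14.6 lifetimes. The flask holds 22.1% of its starting material at 1.00 h, where the reckoning gave 23.1%, then 0.0323% at 5.00 h, and a tenfold time leaves the share where it stands.

In the neighbour flask with 0.90 M of starting material, the same τ counts the same 14.6 lifetimes and so expects <0.001% left. That flask ends with 0% left and a share of 48.9%, higher than this flask's by 1.1 percentage points.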